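**Assumptions.** (i) Drimane numbering is used for the decalin (C11 = CH2 on C9, C12 = 8‑Me, the 4α carbon carries the OH). The six‑ring carbons of the epoxyquinol are C1′ (alkylated epoxide C), C2′ (epoxide CH), C3′ (C=O), C4′ (C–CH2OH), C5′ (=CH), C6′ (CHOH). (ii) In Step 10, L‑(+)‑DIPT is written as the tartrate that gives the required epoxide face; if the facial sense is the reverse, D‑(−)‑DIPT is used instead.

## Retrosynthetic overview

1. Target ⇐ ketal hydrolysis and anti‑selective C6′=O reduction of epoxy quinone monoketal 12 ⇐ hydroxyl‑directed asymmetric nucleophilic epoxidation of quinone monoketal 11.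
2. 11 ⇐ hypervalent‑iodine oxidative dearomatization of the unprotected p‑methoxyphenol 10 (key step: the benzene ring becomes the epoxyquinol carbocycle).
3. Rings A and B are formed together, before dearomatization, by an epoxide‑initiated cation–olefin bicyclization of aryl epoxy‑diene 7; the 3‑OH is then excised.
4. 7 ⇐ SeO2 oxidation and Sharpless epoxidation of farnesyl arene 5 ⇐ ortho C‑farnesylation of phenol 3 ⇐ 2,5‑dimethoxybenzaldehyde + farnesyl bromide.

## Route

**Step 1**
Reactants: 1, 2,5‑dimethoxybenzaldehyde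
Product: 2, 5‑hydroxy‑2‑methoxybenzaldehyde
Conditions: conc. H2SO4, 50 °C; ice/H2O
Reagents that add atoms: none
Why: Regioselective acid‑mediated aryl methyl ether cleavage; the 2‑OMe is deactivated by conjugation with the protonated formyl group, so only the non‑conjugated 5‑OMe is protonated and demethylated.

**Step 2**
Reactants: 2, 5‑hydroxy‑2‑methoxybenzaldehyde
Product: 3, 3‑(hydroxymethyl)‑4‑methoxyphenol
Conditions: NaBH4, MeOH, 0 °C
Reagents that add atoms: none
Why: Chemoselective borohydride reduction of the aryl aldehyde.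

**Step 3**
Reactants: 3, 3‑(hydroxymethyl)‑4‑methoxyphenol; 4, (2E,6E)‑farnesyl bromide
Product: 5, 2‑methoxy‑5‑(pivaloyloxy)‑4‑[(2E,6E)‑3,7,11‑trimethyldodeca‑2,6,10‑trienyl]benzyl pivalate
Conditions: NaH (1.0 equiv), PhMe, 0 °C→rt; 4, rt; then PivCl (2.5 equiv), Et3N, DMAP, 0 °C→rt (one pot)
Reagents that add atoms: pivaloyl chloride, CC(C)(C)C(=O)Cl
Why: Ortho C‑alkylation of a sodium phenoxide in a non‑polar solvent (SN2 at the allylic bromide, E,E retained) at the less hindered ortho carbon, para being blocked by OMe; in‑situ acylation masks the phenol (which would otherwise trap the C8 cation as a chroman in Step 6) and the benzylic alcohol.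

**Step 4**
Reactants: 5
Product: 6, the (10E)‑12‑hydroxyfarnesyl analogue of 5
Conditions: SeO2 (0.3 equiv), t‑BuOOH, salicylic acid (cat.), CH2Cl2, 0 °C→rt; then NaBH4, MeOH, 0 °C
Reagents that add atoms: selenium dioxide, O=[Se]=O (t‑BuOOH, CC(C)(C)OO, as re‑oxidant)
Why: Sharpless SeO2/TBHP allylic oxidation (ene then [2,3] shift), selective for the (E)‑methyl of the terminal trisubstituted alkene; the borohydride work‑up returns any over‑oxidized enal to the alcohol.

**Step 5**
Reactants: 6
Product: 7, the (2S,3S)‑epoxy alcohol [farnesyl C10(S), C11(S)]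
Conditions: Ti(OiPr)4 (10 mol %), L‑(+)‑DET (12 mol %), t‑BuOOH, 4 Å MS, CH2Cl2, −25 °C
Reagents that add atoms: tert‑butyl hydroperoxide, CC(C)(C)OO
Why: Sharpless asymmetric epoxidation of an (E)‑2‑methyl allylic alcohol; L‑(+)‑tartrate gives the (2S,3S)‑epoxide under reagent control, the only external source of chirality for the decalin.

**Step 6**
Reactants: 7
Product: 8, bicyclic diol: drim‑7‑ene (5α‑H, 9α‑H, 10β‑Me) with 3β‑OH, 4α‑CH2OH, 4β‑Me, C11 attached to C4 of the 2‑methoxy‑5‑(pivaloyloxy)benzyl pivalate ring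
Conditions: ZrCl4 (1.5 equiv), CH2Cl2, −78→−40 °C; aq. NaHCO3
Reagents that add atoms: none
Why: Epoxide‑initiated cation–olefin (Stork–Eschenmoser) bicyclization through a chair–chair transition state: the 6,7‑alkene opens the tertiary C–O bond with inversion, so the (E)‑CH2OH becomes 4α‑equatorial, the retained C–O becomes 3β‑OH, the E,E geometry gives the trans ring fusion and the equatorial C9 side chain, and ZrCl4 is chosen for its preference for endocyclic (Δ7) proton loss.

**Step 7**
Reactants: 8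
Product: 9, cyclic 3β‑O,4α‑CH2O thionocarbonate of 8
Conditions: 1,1′‑thiocarbonyldiimidazole, DMAP (cat.), PhMe, 80 °C
Reagents that add atoms: 1,1′‑thiocarbonyldiimidazole, S=C(n1ccnc1)n1ccnc1
Why: The diequatorial 1,3‑diol is the only free hydroxyl pair and closes to the six‑membered thionocarbonate.

**Step 8**
Reactants: 9
Product: 10, 5‑(hydroxymethyl)‑4‑methoxy‑2‑{[4α‑(hydroxymethyl)drim‑7‑en‑11‑yl]}phenol (the decalin of the target, with three free OH groups)
Conditions: Bu3SnH, AIBN, PhMe, 110 °C; then LiAlH4, THF, 0 °C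
Reagents that add atoms: none
Why: Barton‑type radical deoxygenation of a cyclic thionocarbonate: β‑scission gives the secondary C3 radical in preference to the primary neopentyl one, so only the 3‑oxygen is removed; LiAlH4 then cleaves the residual thiocarbonate and both pivalates.

**Step 9 (key step)**
Reactants: 10
Product: 11, 2‑{[4α‑(hydroxymethyl)drim‑7‑en‑11‑yl]}‑5‑(hydroxymethyl)‑4,4‑dimethoxycyclohexa‑2,5‑dien‑1‑one
Conditions: PhI(OAc)2, NaHCO3, MeOH, 0 °C
Reagents that add atoms: methanol, CO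
Why: Hypervalent‑iodine oxidative dearomatization of a p‑methoxyphenol to the quinone monoketal (MeOH adds para, at the OMe‑bearing carbon), run on the unprotected triol so that the free C4′‑CH2OH is available to direct Step 10; this places the free carbonyl at C6′ and makes C2′ the only unsubstituted enone β‑carbon.

**Step 10**
Reactants: 11
Product: 12, (5S,6R)‑5,6‑epoxy‑6‑{[4α‑(hydroxymethyl)drim‑7‑en‑11‑yl]}‑3‑(hydroxymethyl)‑4,4‑dimethoxycyclohex‑2‑en‑1‑one
Conditions: Ph3COOH, NaHMDS, L‑(+)‑DIPT, PhMe, −60→−40 °C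
Reagents that add atoms: trityl hydroperoxide, OOC(c1ccccc1)(c1ccccc1)c1ccccc1
Why: Tartrate‑mediated nucleophilic (Weitz–Scheffer) epoxidation of a hydroxymethyl quinone monoketal: the sodium alkoxide of the CH2OH delivers the peroxide across the ketal carbon to C2′ (C4′ is β,β‑disubstituted and unreactive), and the tartrate selects the epoxide face, setting C1′ and C2′ under reagent control.

**Step 11**
Reactants: 12
Product: 13, (1R,5S,6S)‑5,6‑epoxy‑6‑{[4α‑(hydroxymethyl)drim‑7‑en‑11‑yl]}‑3‑(hydroxymethyl)‑4,4‑dimethoxycyclohex‑2‑en‑1‑ol (OH trans to the epoxide oxygen)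
Conditions: DIBAL‑H (4 equiv), THF, −78 °C; Rochelle salt
Reagents that add atoms: none
Why: 1,2‑Reduction of the only ketone; hydride arrives on the face opposite the large C1′ side chain, which is the epoxide‑oxygen face (reinforced by Al–epoxide coordination), giving the C6′‑OH anti to the epoxide.

**Step 12**
Reactants: 13
Product: 14, Epoxypholamin A
Conditions: montmorillonite K10, wet CH2Cl2, rt (or 5 % aq. HF, MeCN, 0 °C)
Reagents that add atoms: water, O
Why: Mild acid hydrolysis of the dimethyl ketal unveils the C3′ enone without disturbing the epoxide, the allylic alcohol or the Δ7 alkene; no stereocenter is touched.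

## Compound list

1 | 2,5‑dimethoxybenzaldehyde | COc1ccc(OC)c(C=O)c1 | starting material
2 | 5‑hydroxy‑2‑methoxybenzaldehyde | COc1ccc(O)cc1C=O | intermediate
3 | 3‑(hydroxymethyl)‑4‑methoxyphenol | COc1ccc(O)cc1CO | intermediate
4 | (2E,6E)‑farnesyl bromide | CC(C)=CCC/C(C)=C/CC/C(C)=C/CBr | starting material
5 | 2‑methoxy‑5‑(pivaloyloxy)‑4‑[(2E,6E)‑farnesyl]benzyl pivalate | COc1cc(C/C=C(\C)CC/C=C(\C)CCC=C(C)C)c(OC(=O)C(C)(C)C)cc1COC(=O)C(C)(C)C | intermediate
6 | (10E)‑12‑hydroxyfarnesyl analogue of 5 | COc1cc(C/C=C(\C)CC/C=C(\C)CC/C=C(\C)CO)c(OC(=O)C(C)(C)C)cc1COC(=O)C(C)(C)C | intermediate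
7 | (2S,3S)‑epoxy alcohol (farnesyl 10S,11S) | COc1cc(C/C=C(\C)CC/C=C(\C)CC[C@@H]2O[C@@]2(C)CO)c(OC(=O)C(C)(C)C)cc1COC(=O)C(C)(C)C | intermediate
8 | (3S,4R,5R,9S,10R)‑3β‑hydroxy‑4α‑(hydroxymethyl)drim‑7‑en‑11‑yl arene bis‑pivalate | CC1=CC[C@H]2[C@](C)(CO)[C@@H](O)CC[C@]2(C)[C@H]1Cc1cc(OC)c(COC(=O)C(C)(C)C)cc1OC(=O)C(C)(C)C | intermediate
9 | cyclic 3,4α‑CH2 thionocarbonate of 8 | CC1=CC[C@H]2[C@]3(C)COC(=S)O[C@H]3CC[C@]2(C)[C@H]1Cc1cc(OC)c(COC(=O)C(C)(C)C)cc1OC(=O)C(C)(C)C | intermediate
10 | 5‑(hydroxymethyl)‑4‑methoxy‑2‑{[(4R,5R,9S,10R)‑4α‑(hydroxymethyl)drim‑7‑en‑11‑yl]}phenol | CC1=CC[C@H]2[C@](C)(CO)CCC[C@]2(C)[C@H]1Cc1cc(OC)c(CO)cc1O | intermediate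
11 | quinone monoketal (4,4‑dimethoxycyclohexa‑2,5‑dienone) | CC1=CC[C@H]2[C@](C)(CO)CCC[C@]2(C)[C@H]1CC1=CC(OC)(OC)C(CO)=CC1=O | intermediate
12 | (5S,6R)‑epoxy ketone monoketal | CC1=CC[C@H]2[C@](C)(CO)CCC[C@]2(C)[C@H]1C[C@@]12O[C@@H]1C(OC)(OC)C(CO)=CC2=O | intermediate
13 | (1R,5S,6S)‑epoxy alcohol monoketal | CC1=CC[C@H]2[C@](C)(CO)CCC[C@]2(C)[C@H]1C[C@@]12O[C@@H]1C(OC)(OC)C(CO)=C[C@H]2O | intermediate
14 | Epoxypholamin A, (4R,5S,6S)‑5,6‑epoxy‑4‑hydroxy‑2‑(hydroxymethyl)‑5‑{[(4R,5R,9S,10R)‑4α‑(hydroxymethyl)drim‑7‑en‑11‑yl]}cyclohex‑2‑en‑1‑one | CC1=CC[C@H]2[C@](C)(CO)CCC[C@]2(C)[C@H]1C[C@@]12O[C@@H]1C(=O)C(CO)=C[C@H]2O | target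

## Step count and risks

Total steps: 12 (Step 3 is a one‑pot alkylation/acylation; Step 8 a reduction with reductive work‑up). Longest linear sequence: 12.

Steps most likely to fail:

1. **Step 6 (bicyclization).** The risks are a Δ7/Δ8(12) alkene mixture, a competing semipinacol hydride shift of the epoxy alcohol, and Friedel–Crafts or benzylic‑ester side reactions of the arene. Fallback: change to a radical manifold, using Cp2TiCl (Ti(III)) epoxide‑opening bicyclization of 7 under neutral conditions to give the exocyclic Δ8(12) alkene, followed by a Co–H (hydrogen‑atom‑transfer) isomerization to Δ7. This costs one step, and C4 epimers would need separating.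

2. **Step 10 (directed asymmetric epoxidation).** The facial sense and selectivity are untested with an α‑alkyl enone and a second free hydroxyl. Fallback: change from reagent to auxiliary control by exchanging the dimethyl ketal of 11 for a C2‑symmetric (2R,4R)‑ or (2S,4S)‑pentane‑2,4‑diol ketal and epoxidizing with TrOOH/KHMDS; the auxiliary is removed in the same final hydrolysis (one extra step).

3. **Step 11 (anti‑selective reduction).** If hydride instead adds anti to the epoxide and gives the syn alcohol, invert C6′ by Mitsunobu reaction (p‑nitrobenzoic acid, DIAD, PPh3, then K2CO3/MeOH) before the ketal hydrolysis.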